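**Strategy**

The flavanone is cut at ring A: the 5,7-dioxygenated benzene ring fused to pyranone ring C through C4a–C8a is removed entirely (bonds C4a–C5, C5–C6, C7–C8, C8–C8a). One operation, a photo-Wolff rearrangement followed by ketene–alkyne [2+2], 4π opening and 6π closure, rebuilds it from an (S)-2-aryl-6-(diazoacetyl)-2,3-dihydro-4H-pyran-4-one and (triisopropylsiloxy)acetylene; the ketene carbonyl becomes the C5 hydroxyl and the siloxy carbon C7. The precursor already holds the C2 stereocentre (asymmetric vinylogous aldol) and the geranylated B ring, whose 2'-oxygen is silylated, not acetal-protected, so that a single buffered fluoride step ends the synthesis.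

Key step: step 12

Remark: the antipode of the aldol catalyst needed for Si-face addition to aldehyde 9 is taken as (S,S) by analogy with benzaldehyde-type substrates; the configuration of 14 would be verified (Mosher ester) and the antipode used if the sense is opposite.

Abbreviations: geranyl = (2E)-3,7-dimethylocta-2,6-dien-1-yl; Ar = 5-geranyl-4-methoxy-2-(triisopropylsilyloxy)phenyl; TIPS = triisopropylsilyl; TMS = trimethylsilyl.

**Route**

Step 1
Reactants: 1 2-hydroxy-4-methoxybenzaldehyde
Product: 2 5-bromo-2-hydroxy-4-methoxybenzaldehyde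
Conditions: NBS, MeCN, 0 °C to rt
Reagents that add atoms: N-bromosuccinimide, O=C1CCC(=O)N1Br
Why: Electrophilic aromatic bromination should go to C5, which is para to the hydroxyl and ortho to the methoxy group, whereas C3 is flanked by two substituents.

Step 2
Reactants: 2 5-bromo-2-hydroxy-4-methoxybenzaldehyde
Product: 3 5-bromo-4-methoxy-2-(triisopropylsilyloxy)benzaldehyde
Conditions: TIPSCl, imidazole, DMF, rt
Reagents that add atoms: triisopropylsilyl chloride, CC(C)[Si](Cl)(C(C)C)C(C)C
Why: Imidazole-mediated O-silylation of a phenol gives a bulky aryl silyl ether that tolerates organolithium, Lewis acid and mild Brønsted acid steps and is cleaved by fluoride at the end.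

Step 3
Reactants: 3 5-bromo-4-methoxy-2-(triisopropylsilyloxy)benzaldehyde
Product: 4 5-bromo-4-methoxy-2-(triisopropylsilyloxy)benzaldehyde dimethyl acetal
Conditions: HC(OMe)3, MeOH, PPTS (cat.), rt; Et3N quench
Reagents that add atoms: trimethyl orthoformate, COC(OC)OC; methanol, CO
Why: Acid-catalysed acetalisation with the orthoformate as water scavenger masks the aldehyde for the organolithium step, and the aryl TIPS ether is stable to catalytic PPTS.

Step 4
Reactants: 4 5-bromo-4-methoxy-2-(triisopropylsilyloxy)benzaldehyde dimethyl acetal; 5 geranyl bromide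
Product: 9 5-geranyl-4-methoxy-2-(triisopropylsilyloxy)benzaldehyde, via aryllithium 6 (not isolated), via arylcopper 7 (not isolated), via geranylated dimethyl acetal 8 (not isolated)
Conditions: n-BuLi, THF, −78 °C; CuBr·SMe2, −78 to −40 °C; 5, to 0 °C; then 1 M HCl, THF, 0 °C
Reagents that add atoms: water, O
Why: Bromine–lithium exchange, transmetalation to the arylcopper species and SN2 allylic substitution at the primary carbon of geranyl bromide should give the linear product with the (E)-alkene intact, and the electron-rich dimethyl acetal hydrolyses on the brief acidic work-up.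

Step 5
Reactants: 10 ethyl 2,4-dioxopentanoate
Product: 12 ethyl (2Z)-2,4-bis(trimethylsilyloxy)penta-2,4-dienoate, via mono-silyl enol ether 11 (not isolated)
Conditions: TMSOTf (2.2 equiv), Et3N, Et2O, 0 °C to rt; used crude after filtration under argon
Reagents that add atoms: trimethylsilyl triflate, C[Si](C)(C)OS(=O)(=O)C(F)(F)F
Why: Soft enolisation with TMSOTf/Et3N silylates first the enolised 1,3-dicarbonyl unit and then the methyl ketone, giving the cross-conjugated bis-silyl dienolate in the way 2,4-bis(silyloxy)penta-1,3-dienes are made from 1,3-diketones.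

Step 6
Reactants: 9 5-geranyl-4-methoxy-2-(triisopropylsilyloxy)benzaldehyde; 12 ethyl (2Z)-2,4-bis(trimethylsilyloxy)penta-2,4-dienoate
Product: 14 ethyl (6S)-6-Ar-6-hydroxy-2,4-dioxohexanoate (largely enolised), via trichlorosilyl aldolate 13 (not isolated)
Conditions: SiCl4 (1.5 equiv), (S,S)-bisphosphoramide (pentamethylene-linked binaphthyl-2,2'-diamine phosphoramide dimer, 5 mol %), i-Pr2NEt (10 mol %), CH2Cl2, −78 °C; then sat. aq. NaHCO3, 0 °C
Reagents that add atoms: none
Why: In this Lewis-base-catalysed vinylogous Mukaiyama aldol of a methyl-ketone trimethylsilyl enol ether with an aromatic aldehyde, the terminal CH2 of 12 (its most nucleophilic carbon) adds to the aldehyde held by the chiral phosphoramide-bound trichlorosilyl cation, which exposes the Si face and so sets the (S)-carbinol, and the work-up removes both silyl groups.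

Step 7
Reactants: 14 ethyl (6S)-6-Ar-6-hydroxy-2,4-dioxohexanoate
Product: 16 ethyl (2S)-2-Ar-4-oxo-3,4-dihydro-2H-pyran-6-carboxylate, via cyclic hemiketal 15 (not isolated)
Conditions: CSA (10 mol %), 4 Å MS, CH2Cl2, 0 °C to rt
Reagents that add atoms: none
Why: Acid-catalysed cyclodehydration of a δ-hydroxy-1,3-dicarbonyl compound proceeds by 6-exo-trig addition of the hydroxyl to the keto-ester carbonyl and loss of water from hemiketal 15 to the vinylogous ester, and since the C–O bond at the stereocentre is never broken the (S) configuration is kept.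

Step 8
Reactants: 16 ethyl (2S)-2-Ar-4-oxo-3,4-dihydro-2H-pyran-6-carboxylate
Product: 18 (2S)-2-Ar-4-oxo-3,4-dihydro-2H-pyran-6-carboxylic acid, via trimethylstannyl ester 17 (not isolated)
Conditions: Me3SnOH (3 equiv), ClCH2CH2Cl, 70 °C; then cold 0.1 M HCl wash
Reagents that add atoms: trimethyltin hydroxide, C[Sn](C)(C)O
Why: Trimethyltin hydroxide cleaves the ester by a neutral tin-assisted acyl substitution, avoiding free hydroxide that could attack the aryl silyl ether or open the pyranone by β-elimination across C3/C2–O1.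

Step 9
Reactants: 18 (2S)-2-Ar-4-oxo-3,4-dihydro-2H-pyran-6-carboxylic acid
Product: 20 (S)-6-(2-diazoacetyl)-2-Ar-2,3-dihydro-4H-pyran-4-one, via mixed anhydride 19 (not isolated)
Conditions: i-BuOCOCl, N-methylmorpholine, THF, −20 °C; then CH2N2 (excess), Et2O, 0 °C
Reagents that add atoms: diazomethane, C=[N+]=[N-]
Why: Acylation of diazomethane by a mixed carbonic anhydride (Arndt–Eistert-type diazoketone synthesis) runs at 0 °C under nearly neutral conditions and should be much faster than dipolar cycloaddition to the donor–acceptor C5=C6 bond.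

Step 10
Reactants: 21 (trimethylsilyl)acetylene
Product: 24 triisopropyl{[(trimethylsilyl)ethynyl]oxy}silane, via lithium acetylide 22 (not isolated), via lithium ynolate 23 (not isolated)
Conditions: n-BuLi, THF, −78 °C; LiOOt-Bu (from t-BuOOH and LiHMDS), −78 to 0 °C; TIPSOTf, −78 to 0 °C
Reagents that add atoms: tert-butyl hydroperoxide, CC(C)(C)OO; triisopropylsilyl triflate, CC(C)[Si](OS(=O)(=O)C(F)(F)F)(C(C)C)C(C)C
Why: Oxidation of a lithium acetylide by lithium tert-butyl peroxide gives the lithium ynolate, which the hard, bulky silyl triflate should trap on oxygen, as in the standard preparation of triisopropylsilyl ynol ethers from terminal alkynes.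

Step 11
Reactants: 24 triisopropyl{[(trimethylsilyl)ethynyl]oxy}silane
Product: 25 (triisopropylsiloxy)acetylene
Conditions: K2CO3 (cat.), MeOH, 0 °C, short contact; pentane extraction
Reagents that add atoms: none
Why: Base-catalysed methanolysis should cleave the unhindered alkynyl C–SiMe3 bond much faster than the hindered O–Si(i-Pr)3 bond, releasing the terminal siloxyalkyne.

Step 12
Reactants: 20 (S)-6-(2-diazoacetyl)-2-Ar-2,3-dihydro-4H-pyran-4-one; 25 (triisopropylsiloxy)acetylene
Product: 30 (S)-5-hydroxy-2-Ar-7-(triisopropylsilyloxy)chroman-4-one (7,2'-bis-O-TIPS Kuwanon U), via vinylketene 26 (not isolated), via siloxycyclobutenone 27 (not isolated), via dienylketene 28 (not isolated), via cyclohexadienone 29 (not isolated)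
Conditions: 25 (3 equiv), ClCH2CH2Cl (0.05 M), hν (365 nm LED or Hg lamp through Pyrex), 20 °C; then 80 °C in the dark
Reagents that add atoms: none
Why: Proposed new method: irradiation of 20 triggers a Wolff rearrangement in which the C6 alkenyl carbon migrates to the diazo carbon (bond C8–C8a) to give vinylketene 26, whose ketene C=C undergoes [2+2] cycloaddition with the electron-rich alkyne 25 (alkyne CH to the ketene carbonyl carbon, bond C5–C6; siloxy carbon to the ketene CH, bond C7–C8) to give cyclobutenone 27. Heating opens 27 by 4π electrocyclic ring opening to dienylketene 28, ring A is then closed by a thermal 6π electrocyclisation (six-membered carbocycle, bond C4a–C5), and cyclohexadienone 29 tautomerises to phenol 30. The closest known reaction is the Danheiser benzannulation of cyclic α,β-unsaturated α'-diazo ketones with siloxyalkynes, which gives resorcinol monosilyl ethers; new here is that the vinylketene sits on a 4-oxodihydropyran and is therefore α-alkoxy- and β-acyl-substituted. No lasting stereocentre is formed (the sp3 centres of 27 and 29 vanish on aromatisation), and C2 should stay untouched because the whole sequence is neutral. The step needs regioselectivity in the [2+2], secured by the polarisation of the siloxyalkyne against the ketene so that the ketene oxygen ends as 5-OH and the silyloxy group at C7, and selective excitation of the diazo ketone, for which light above 350 nm is chosen because the enone and aryl ether chromophores absorb it only weakly; the alternative oxa-6π closure of 26 to a 2-pyranone is excluded because ketene and C4 carbonyl are trans across the ring C5=C6 bond.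

Step 13
Reactants: 30 (S)-5-hydroxy-2-Ar-7-(triisopropylsilyloxy)chroman-4-one
Product: 31 Kuwanon U, (2S)-5,7-dihydroxy-2-(5-geranyl-2-hydroxy-4-methoxyphenyl)chroman-4-one
Conditions: TBAF (2.5 equiv), AcOH (3 equiv), THF, 0 °C to rt
Reagents that add atoms: none
Why: Fluoride cleaves both aryl triisopropylsilyl ethers, and the acetic acid buffer keeps the phenols protonated so that neither base-induced opening to the chalcone nor quinone-methide formation from the 2'-phenoxide should scramble C2.

**Compound list**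

1 | 2-hydroxy-4-methoxybenzaldehyde | COc1ccc(C=O)c(O)c1 | starting material
2 | 5-bromo-2-hydroxy-4-methoxybenzaldehyde | COc1cc(O)c(C=O)cc1Br | intermediate
3 | 5-bromo-4-methoxy-2-(triisopropylsilyloxy)benzaldehyde | COc1cc(O[Si](C(C)C)(C(C)C)C(C)C)c(C=O)cc1Br | intermediate
4 | 5-bromo-4-methoxy-2-(triisopropylsilyloxy)benzaldehyde dimethyl acetal | COc1cc(O[Si](C(C)C)(C(C)C)C(C)C)c(C(OC)OC)cc1Br | intermediate
5 | geranyl bromide, (2E)-1-bromo-3,7-dimethylocta-2,6-diene | BrC/C=C(\C)CCC=C(C)C | starting material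
6 | [5-(dimethoxymethyl)-2-methoxy-4-(triisopropylsilyloxy)phenyl]lithium | COc1cc(O[Si](C(C)C)(C(C)C)C(C)C)c(C(OC)OC)cc1[Li] | intermediate
7 | [5-(dimethoxymethyl)-2-methoxy-4-(triisopropylsilyloxy)phenyl]copper(I) | COc1cc(O[Si](C(C)C)(C(C)C)C(C)C)c(C(OC)OC)cc1[Cu] | intermediate
8 | 5-geranyl-4-methoxy-2-(triisopropylsilyloxy)benzaldehyde dimethyl acetal | COc1cc(O[Si](C(C)C)(C(C)C)C(C)C)c(C(OC)OC)cc1C/C=C(\C)CCC=C(C)C | intermediate
9 | 5-geranyl-4-methoxy-2-(triisopropylsilyloxy)benzaldehyde | COc1cc(O[Si](C(C)C)(C(C)C)C(C)C)c(C=O)cc1C/C=C(\C)CCC=C(C)C | intermediate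
10 | ethyl 2,4-dioxopentanoate | CCOC(=O)C(=O)CC(C)=O | starting material
11 | ethyl (2Z)-4-oxo-2-(trimethylsilyloxy)pent-2-enoate | CCOC(=O)/C(O[Si](C)(C)C)=C/C(C)=O | intermediate
12 | ethyl (2Z)-2,4-bis(trimethylsilyloxy)penta-2,4-dienoate | CCOC(=O)/C(O[Si](C)(C)C)=C/C(=C)O[Si](C)(C)C | intermediate
13 | ethyl (2Z,6S)-6-Ar-4-oxo-6-(trichlorosilyloxy)-2-(trimethylsilyloxy)hex-2-enoate | COc1cc(O[Si](C(C)C)(C(C)C)C(C)C)c([C@@H](O[Si](Cl)(Cl)Cl)CC(=O)/C=C(\O[Si](C)(C)C)C(=O)OCC)cc1C/C=C(\C)CCC=C(C)C | intermediate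
14 | ethyl (6S)-6-Ar-6-hydroxy-2,4-dioxohexanoate (drawn as the keto form) | COc1cc(O[Si](C(C)C)(C(C)C)C(C)C)c([C@@H](O)CC(=O)CC(=O)C(=O)OCC)cc1C/C=C(\C)CCC=C(C)C | intermediate
15 | ethyl (6S)-6-Ar-2-hydroxy-4-oxotetrahydro-2H-pyran-2-carboxylate (anomers) | COc1cc(O[Si](C(C)C)(C(C)C)C(C)C)c([C@@H]2CC(=O)CC(O)(C(=O)OCC)O2)cc1C/C=C(\C)CCC=C(C)C | intermediate
16 | ethyl (2S)-2-Ar-4-oxo-3,4-dihydro-2H-pyran-6-carboxylate | COc1cc(O[Si](C(C)C)(C(C)C)C(C)C)c([C@@H]2CC(=O)C=C(C(=O)OCC)O2)cc1C/C=C(\C)CCC=C(C)C | intermediate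
17 | trimethylstannyl (2S)-2-Ar-4-oxo-3,4-dihydro-2H-pyran-6-carboxylate | COc1cc(O[Si](C(C)C)(C(C)C)C(C)C)c([C@@H]2CC(=O)C=C(C(=O)O[Sn](C)(C)C)O2)cc1C/C=C(\C)CCC=C(C)C | intermediate
18 | (2S)-2-Ar-4-oxo-3,4-dihydro-2H-pyran-6-carboxylic acid | COc1cc(O[Si](C(C)C)(C(C)C)C(C)C)c([C@@H]2CC(=O)C=C(C(=O)O)O2)cc1C/C=C(\C)CCC=C(C)C | intermediate
19 | mixed anhydride of 18 with isobutyl hydrogen carbonate | COc1cc(O[Si](C(C)C)(C(C)C)C(C)C)c([C@@H]2CC(=O)C=C(C(=O)OC(=O)OCC(C)C)O2)cc1C/C=C(\C)CCC=C(C)C | intermediate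
20 | (S)-6-(2-diazoacetyl)-2-[5-geranyl-4-methoxy-2-(triisopropylsilyloxy)phenyl]-2,3-dihydro-4H-pyran-4-one | COc1cc(O[Si](C(C)C)(C(C)C)C(C)C)c([C@@H]2CC(=O)C=C(C(=O)C=[N+]=[N-])O2)cc1C/C=C(\C)CCC=C(C)C | intermediate
21 | (trimethylsilyl)acetylene | C[Si](C)(C)C#C | starting material
22 | lithium (trimethylsilyl)acetylide | C[Si](C)(C)C#C[Li] | intermediate
23 | lithium 2-(trimethylsilyl)ethynolate | C[Si](C)(C)C#CO[Li] | intermediate
24 | triisopropyl{[(trimethylsilyl)ethynyl]oxy}silane | C[Si](C)(C)C#CO[Si](C(C)C)(C(C)C)C(C)C | intermediate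
25 | (triisopropylsiloxy)acetylene | C#CO[Si](C(C)C)(C(C)C)C(C)C | intermediate
26 | (S)-2-Ar-6-(2-oxoethenyl)-2,3-dihydro-4H-pyran-4-one (vinylketene) | COc1cc(O[Si](C(C)C)(C(C)C)C(C)C)c([C@@H]2CC(=O)C=C(C=C=O)O2)cc1C/C=C(\C)CCC=C(C)C | intermediate
27 | 4-[(2S)-2-Ar-4-oxo-3,4-dihydro-2H-pyran-6-yl]-3-(triisopropylsilyloxy)cyclobut-2-en-1-one (epimers at the ring CH) | COc1cc(O[Si](C(C)C)(C(C)C)C(C)C)c([C@@H]2CC(=O)C=C(C3C(=O)C=C3O[Si](C(C)C)(C(C)C)C(C)C)O2)cc1C/C=C(\C)CCC=C(C)C | intermediate
28 | (S)-2-Ar-6-[(1E)-4-oxo-2-(triisopropylsilyloxy)buta-1,3-dien-1-yl]-2,3-dihydro-4H-pyran-4-one (dienylketene) | COc1cc(O[Si](C(C)C)(C(C)C)C(C)C)c([C@@H]2CC(=O)C=C(/C=C(O[Si](C(C)C)(C(C)C)C(C)C)\C=C=O)O2)cc1C/C=C(\C)CCC=C(C)C | intermediate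
29 | (2S)-2-Ar-7-(triisopropylsilyloxy)-2,3-dihydro-4H-chromene-4,5(4aH)-dione (epimers at C4a) | COc1cc(O[Si](C(C)C)(C(C)C)C(C)C)c([C@@H]2CC(=O)C3C(=O)C=C(O[Si](C(C)C)(C(C)C)C(C)C)C=C3O2)cc1C/C=C(\C)CCC=C(C)C | intermediate
30 | (S)-5-hydroxy-2-[5-geranyl-4-methoxy-2-(triisopropylsilyloxy)phenyl]-7-(triisopropylsilyloxy)chroman-4-one | COc1cc(O[Si](C(C)C)(C(C)C)C(C)C)c([C@@H]2CC(=O)c3c(O)cc(O[Si](C(C)C)(C(C)C)C(C)C)cc3O2)cc1C/C=C(\C)CCC=C(C)C | intermediate
31 | Kuwanon U, (2S)-5,7-dihydroxy-2-(5-geranyl-2-hydroxy-4-methoxyphenyl)chroman-4-one | COc1cc(O)c([C@@H]2CC(=O)c3c(O)cc(O)cc3O2)cc1C/C=C(\C)CCC=C(C)C | target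

**Step count and risks**

Total steps: 13. Longest linear sequence: 10 steps (1–4, 6–9, 12, 13).

Steps most likely to fail:

1. Step 12 (proposed new method). The dihydropyranone enone may be excited in competition with the diazo ketone, the electron-poor vinylketene may oligomerise or be trapped by the phenol already formed, or the chromanone product may open under the light. Fallback with known chemistry, setting out from aldehyde 9 and returning at target 31: ring A is brought in ready-made by the thiourea-catalysed flavanone synthesis. Methyl 2,4,6-trihydroxybenzoate is bis-silylated (TIPSCl, imidazole) to methyl 2-hydroxy-4,6-bis(triisopropylsilyloxy)benzoate F1. Claisen condensation of F1 with the lithium enolate of tert-butyl acetate gives tert-butyl 3-[2-hydroxy-4,6-bis(triisopropylsilyloxy)phenyl]-3-oxopropanoate F2. Knoevenagel condensation of F2 with 9 (piperidinium acetate, toluene) gives the alkylidene β-keto ester F3. A cinchona-alkaloid thiourea (the pseudoenantiomer that leads to 2S) catalyses the intramolecular oxa-Michael addition to tert-butyl (2S)-5,7,2'-tris-O-TIPS-flavanone-3-carboxylate F4. Acid-mediated loss of the tert-butyl ester and decarboxylation (TsOH, toluene, 80 °C) gives 5,7,2'-tris-O-triisopropylsilyl Kuwanon U F5, and the conditions of step 13 then give 31.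

2. Step 6. Facial selectivity may be poor, or the ester-deactivated dienolate may add too slowly at −78 °C. Fallback, setting out from aldehyde 9 and returning at 14: Keck allylation (allyltributylstannane, Ti(Oi-Pr)4 with (S)-BINOL, the antipode that gives Si-face addition in the accepted model) gives the (S)-homoallylic alcohol F6. Wacker oxidation of the terminal alkene (PdCl2, CuCl, O2, DMF–H2O; the trisubstituted geranyl alkenes should not react) gives the (S)-β-hydroxy methyl ketone F7. The dianion of F7 (LiHMDS, 2.2 equiv, THF, −78 °C) is acylated at the methyl terminus with diethyl oxalate to give 14.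

3. Step 11. Methanolysis may attack the O–Si bond of the ynol ether as fast as the C–Si bond, so that the siloxyalkyne is lost as an ester. Fallback, setting out from 20 and 24 and returning at target 31: the desilylation is left out and diazo ketone 20 is irradiated with the bis-silyl alkyne 24 itself under the conditions of step 12. With the same polarity-controlled regiochemistry this should give the 6-trimethylsilyl analogue of 30, (S)-5-hydroxy-2-Ar-6-(trimethylsilyl)-7-(triisopropylsilyloxy)chroman-4-one F8. The buffered fluoride conditions of step 13, with longer time or more acetic acid, should then remove both O-silyl groups and, by ipso-protodesilylation of the C6–Si bond flanked by two oxygens, the C-silyl group, giving 31.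

Further compounds
F1 | step 12 | methyl 2-hydroxy-4,6-bis(triisopropylsilyloxy)benzoate | COC(=O)c1c(O)cc(O[Si](C(C)C)(C(C)C)C(C)C)cc1O[Si](C(C)C)(C(C)C)C(C)C
F2 | step 12 | tert-butyl 3-[2-hydroxy-4,6-bis(triisopropylsilyloxy)phenyl]-3-oxopropanoate | CC(C)(C)OC(=O)CC(=O)c1c(O)cc(O[Si](C(C)C)(C(C)C)C(C)C)cc1O[Si](C(C)C)(C(C)C)C(C)C
F3 | step 12 | tert-butyl 2-[2-hydroxy-4,6-bis(triisopropylsilyloxy)benzoyl]-3-Ar-prop-2-enoate (E/Z mixture) | CC(C)(C)OC(=O)C(=Cc1cc(C/C=C(\C)CCC=C(C)C)c(OC)cc1O[Si](C(C)C)(C(C)C)C(C)C)C(=O)c1c(O)cc(O[Si](C(C)C)(C(C)C)C(C)C)cc1O[Si](C(C)C)(C(C)C)C(C)C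
F4 | step 12 | tert-butyl (2S)-2-Ar-4-oxo-5,7-bis(triisopropylsilyloxy)chroman-3-carboxylate (C3 epimers) | COc1cc(O[Si](C(C)C)(C(C)C)C(C)C)c([C@@H]2C(C(=O)OC(C)(C)C)C(=O)c3c(O[Si](C(C)C)(C(C)C)C(C)C)cc(O[Si](C(C)C)(C(C)C)C(C)C)cc3O2)cc1C/C=C(\C)CCC=C(C)C
F5 | step 12 | (S)-2-Ar-5,7-bis(triisopropylsilyloxy)chroman-4-one (5,7,2'-tris-O-TIPS Kuwanon U) | COc1cc(O[Si](C(C)C)(C(C)C)C(C)C)c([C@@H]2CC(=O)c3c(O[Si](C(C)C)(C(C)C)C(C)C)cc(O[Si](C(C)C)(C(C)C)C(C)C)cc3O2)cc1C/C=C(\C)CCC=C(C)C
F6 | step 6 | (1S)-1-Ar-but-3-en-1-ol | COc1cc(O[Si](C(C)C)(C(C)C)C(C)C)c([C@@H](O)CC=C)cc1C/C=C(\C)CCC=C(C)C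
F7 | step 6 | (4S)-4-Ar-4-hydroxybutan-2-one | COc1cc(O[Si](C(C)C)(C(C)C)C(C)C)c([C@@H](O)CC(C)=O)cc1C/C=C(\C)CCC=C(C)C
F8 | step 11 | (S)-5-hydroxy-2-Ar-6-(trimethylsilyl)-7-(triisopropylsilyloxy)chroman-4-one | COc1cc(O[Si](C(C)C)(C(C)C)C(C)C)c([C@@H]2CC(=O)c3c(O)c([Si](C)(C)C)c(O[Si](C(C)C)(C(C)C)C(C)C)cc3O2)cc1C/C=C(\C)CCC=C(C)C
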